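The numbers in the tables come from a simulation on assumed constants, noise included.

Catalyst is a conserved count: what is charged can be spent, and nothing adds to it. Suppose each turnover is a fork for one catalyst unit, round again or lost, with capture agent at 10.0 mM. A unit then gives a fixed amount of target, and the rate falls on a straight line against target made.

| flask | starting material | reagent | capture agent | free catalyst | temperature | remark | time |
|---|---|---|---|---|---|---|---|
| east | 0.010 M | 1.05 equiv | 10 mM | 0.9 mol% | 105 °C | run made earlier |  |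
| south | 0.010 M | 1.05 equiv | 10 mM | 1.6 mol% | 116 °C | run made earlier |  |
| west | 0.010 M | 1.05 equiv | 10 mM | 3.5 mol% | 105 °C | run made earlier |  |
| south-east | 0.010 M | 1.7 equiv | 10 mM | 2.9 mol% | 116 °C | run made earlier |  |
| oak | 0.010 M | 3.20 equiv | 10.0 mM | 2.9 mol% | 110 °C |  | 4.0 h |
| maple | 0.010 M | 0.700 equiv | 10.0 mM | 2.9 mol% | 110 °C |  | 4.0 h |
| ash | 0.030 M | 1.05 equiv | 10.0 mM | 0.8 mol% | 110 °C |  | 4.0 h |
| birch | 0.010 M | 1.05 equiv | 10.0 mM | 2.9 mol% | 110 °C |  | 4.0 h |
| elm | 0.010 M | 1.05 equiv | 10.0 mM | 0.8 mol% | 110 °C |  | 4.0 h |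

| run | time / h | target / % | starting material / % |
|---|---|---|---|
| east | 0.250 | 0 | 99.6 |
| east | 0.417 | 1.0 | 99.2 |
| east | 0.833 | 1.7 | 98.8 |
| east | 1.33 | 2.4 | 97.7 |
| east | 3.00 | 3.8 | 95.4 |
| south | 0.250 | 1.9 | 98.0 |
| south | 0.417 | 2.8 | 97.1 |
| south | 0.833 | 5.3 | 94.2 |
| south | 1.33 | 7.3 | 90.3 |
| south | 3.00 | 14.3 | 85.0 |
| west | 0.500 | 3.1 | 96.2 |
| west | 1.00 | 6.8 | 93.1 |
| west | 1.50 | 9.3 | 89.8 |
| west | 2.50 | 13.0 | 85.2 |
| west | 3.00 | 14.9 | 82.8 |
| south-east | 0.250 | 5.6 | 95.0 |
| south-east | 0.667 | 11.8 | 88.4 |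
| south-east | 1.33 | 19.8 | 79.7 |
| south-east | 2.00 | 24.4 | 73.1 |
| south-east | 3.00 | 30.8 | 67.5 |

(standard deviation of a reading: 0.5 percentage points)

- a reading or a percentage of target counts all its forms, free or not

* the flasks put in order of amount of target, in percent of the starting material charged, best first, at 4.0 h (oak / maple / ash / birch / elm)
* the amount of target, in percent of the starting material charged of the flask you put first, at 4.0 h
* the amount of target, in percent of the starting material charged of the flask you put last, at 4.0 h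

Two slices of the west run, split at 1.50 h, put the zero of that line at 23.4 % target. The south-east run, split at 1.33 h, puts it at 37.5 %. Divided by the catalyst charged, these readings give 6.68 at 105 °C and 12.9 at 116 °C. Interpolated to 110 °C, that is 9.02 units of target per unit of catalyst charged, the turnover number.

Catalyst loading: by hand the ceiling is turnover number times loading. That gives 26.2 % at 2.9 mol% and 7.22 % at 0.8 mol%.

Reagent: this reckoning puts it in the slope of the line, not in the ceiling. The slope of the line is 0.331 h⁻¹ in the west run and 0.539 h⁻¹ in the south-east run. Per unit of reagent concentration the two readings agree at 31.6 M⁻¹ h⁻¹. The filled part of the ceiling is one minus the exponential of minus this constant times reagent concentration times time. At 4.0 h that gives 98.3 % for oak, 73.5 % for birch and elm, and 58.7 % for maple.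

Starting material: ash triples elm's concentration at the same equivalents, so its reagent concentration rises and this reckoning fills 98.1 % of its ceiling. Ash carries elm's loading, 0.8 mol%, so this reckoning gives it elm's ceiling.

The reckoning gives oak 25.7 %, birch 19.2 %, maple 15.4 %, ash 7.08 % and elm 5.30 %.

The forecast differs: oak > ash > birch > maple > elm, with 45 % first and 5.2 % last, and ash near 31. Its ground for ash: “Ash has triple concentrations, so its rate is much higher”.

The flasks give oak > birch > maple > ash > elm: oak 30.0 %, birch 20.0 %, maple 15.5 %, ash 8.38 %, elm 5.91 %.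

    starting material + catalyst intermediate A → catalyst intermediate B (k = 13000 M⁻¹ h⁻¹, Ea = 67.0 kJ mol⁻¹)
    catalyst intermediate B → free catalyst + target (k = 41.0 h⁻¹, Ea = 107 kJ mol⁻¹)
    2 catalyst intermediate A ⇌ resting dimer, settled at all times (K = 13000 M⁻¹, ΔH = −50.0 kJ mol⁻¹)
    reagent + free catalyst ⇌ catalyst intermediate A (K = 960 M⁻¹, k = 370 M⁻¹ h⁻¹, Ea = 80.0 kJ mol⁻¹, ΔH = −13.0 kJ mol⁻¹)
    catalyst intermediate B + capture agent → trapped intermediate (k = 370 M⁻¹ h⁻¹, Ea = 50.0 kJ mol⁻¹)
    reagent + target ⇌ idle adduct, settled at all times (K = 68.0 M⁻¹, ΔH = −48.0 kJ mol⁻¹)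
    (constants at 110 °C)

Forecast and flask part at ash, which gives 8.38 % against the forecast's 31 and a reckoned ceiling of 7.22 %. The neighbour is elm with 2 mol% free catalyst. Its ceiling is 18.0 %, and elm's filled part 73.5 % makes that 13.3 % target. That flask gives 14.2 %, with 1.27 % of the starting material charged standing as trapped intermediate.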